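The data stem from a simulated flask for an exercise, noise included.

| flask | starting material | coupling partner | time |
|---|---|---|---|
| dawn | 300 mM | 450 mM |  |
| noon | 900 mM | 450 mM |  |
| summer | 900 mM | 900 mM | 49 min |

| run | time / min | [product] / mM |
|---|---|---|
| dawn run | 7.0 | 26.5 |
| dawn run | 14 | 73.8 |
| dawn run | 21 | 119.5 |
| dawn run | 28 | 159.9 |
| dawn run | 35 | 189.7 |
| dawn run | 42 | 215.1 |
| dawn run | 49 | 239.7 |
| noon run | 7.0 | 55.2 |
| noon run | 14 | 149.4 |
| noon run | 21 | 243.3 |
| noon run | 28 | 317.4 |
| noon run | 35 | 374.5 |
| noon run | 42 | 405.0 |
| noon run | 49 | 430.6 |

(each reading ± 2 mM)

- reaction order in [starting material] at the outset, round the charge of the dawn run, defined at two percent of the starting material turned into product (one fixed amount of product, the same in the runs compared)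
- product in the summer run at 49 min, as a share of the starting material charged

- Overall: starting material + coupling partner -> product.
- Constant volume, constant temperature.
- A reading of a species includes what of it is bound.
- An order is taken over about fifteen percent of the charge, up and down.

1. Start from the balance: each product takes up one starting material and one coupling partner, so the smaller charge, the limiting reagent, caps the product. In the summer run both charges are 900 mM, so the bound from above is 100% of the starting material.

2. Now the bound from below. The noon run has the same starting material and half the partner, and it reads 430.6 mM at 49 min. If you assume that extra partner does not slow the flask, the summer run reaches at least 47.8%.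

3. Tighten it by hand. In the dawn run 79.9% is the completion, the product at 49 min over the smaller charge, and in the noon run it reads 95.7%.

4. In the dawn run the smaller charge is the starting material, in the noon run it is the partner, and in the summer run the two charges are equal. My own judgement is that its completion lies between those two readings, which gives 79.9% to 95.7%. The readings cannot prove this, since the partner charge is the same in both runs.

5. The forecast gives 63% (range 56% to 70%) and an order of 0.4 (0.28 to 0.62), integrating a rate in the square root of [starting material] over “46 effective minutes”. Its value stands above my lower bound, but its whole range stands below my tightened bracket.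

    starting material ⇌ intermediate (0.06840 min⁻¹, 0.007980 min⁻¹)
    intermediate + coupling partner → product (0.8100 M⁻¹ min⁻¹)
    2 starting material ⇌ idle substrate dimer, settled at all times (10.20 M⁻¹)
    starting material + coupling partner + product → 2 product (0.4794 M⁻² min⁻¹)

The summer run gives 83.7%, and the order is 0.41. Where the fixed amount of product stood, the noon run ran at 6.2 mM min⁻¹ and the dawn run at 4.1 mM min⁻¹, a ratio of 1.5 on 3.00 times the starting material. The summer completion is 83.7%, above the dawn reading and below the noon reading. Completion also times the earlier runs: it reaches half at 26.8 min in the dawn run and at 19.8 min in the noon run.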